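## Retrosynthetic overview

- Ester C–O bond last: Mitsunobu inversion of the (1R)-cycloundecadienol with (Z)-4-hydroxycinnamic acid, itself made by a Still–Gennari olefination.
- The 11-membered carbocycle is the only ring made (the arene is bought); it is closed late at C3=C4 by titanium-induced keto-aldehyde coupling.
- Key bond C5–C6 and the (7E)-alkene come from a Johnson–Claisen [3,3]-sigmatropic rearrangement of a 2-methylallylic alcohol.
- The C1 stereocentre is bought as (R)-epichlorohydrin; C10–C11 is made by reverse prenylation and C2–C3 by dithiane opening of the re-closed epoxide.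

Assumption: locants C1–C11 are those of the cycloundecadienol ring (C1 carbinol, C3=C4 and C7=C8 alkenes, C10 = CMe2); the two Grignard solutions, 2-methyl-1,3-dithiane, triethyl orthoacetate, 4-(TBSO)benzaldehyde and methyl bis(2,2,2-trifluoroethyl)phosphonoacetate are bought.

## Route

Step 1
Reactants: 1 (R)-epichlorohydrin; 2 prenylmagnesium chloride
Product: 4 (2R)-2-(2,2-dimethylbut-3-en-1-yl)oxirane, via chloromagnesium alkoxide 3 (not isolated)
Conditions: Me2C=CHCH2MgCl (1.2 equiv), THF, −40 → 0 °C, no copper salt; then 5 M aq. NaOH, rt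
Reagents that add atoms: none
Why: An allylic Grignard reagent opens the terminal epoxide by SE2′ (allyl-transposed) attack at the CH2 terminus, so its tertiary γ-carbon becomes the quaternary C10, the bought stereocentre is not touched, and NaOH re-closes the oxirane at the former CH2Cl carbon by intramolecular Williamson substitution.

Step 2
Reactants: 4 (2R)-2-(2,2-dimethylbut-3-en-1-yl)oxirane; 5 2-methyl-1,3-dithiane
Product: 8 tert-butyl{[(2R)-4,4-dimethyl-1-(2-methyl-1,3-dithian-2-yl)hex-5-en-2-yl]oxy}dimethylsilane, via 2-lithio-2-methyl-1,3-dithiane 6 (not isolated), via lithium alkoxide 7 (not isolated)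
Conditions: 5, n-BuLi, THF, −30 °C; add 4, −30 → 0 °C; then TBSCl, DMPU, 0 °C → rt
Reagents that add atoms: tert-butyldimethylsilyl chloride (CC(C)(C)[Si](C)(C)Cl)
Why: Corey–Seebach dithiane alkylation, in which the lithiated acetyl-anion equivalent opens the terminal epoxide at its CH2 by SN2 (stereocentre untouched) and the lithium alkoxide is O-silylated in the same flask.

Step 3
Reactants: 8 silyl ether
Product: 10 (5R)-5-[(tert-butyldimethylsilyl)oxy]-3,3-dimethyl-6-(2-methyl-1,3-dithian-2-yl)hexan-1-ol, via B-alkyl-9-BBN adduct 9 (not isolated)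
Conditions: 9-BBN-H (1.5 equiv), THF, 0 °C → rt; then 3 M aq. NaOH, 30% H2O2, 0 °C
Reagents that add atoms: hydrogen peroxide (OO)
Why: Brown hydroboration–oxidation, in which 9-BBN adds anti-Markovnikov to the only monosubstituted alkene and cold alkaline peroxide, a nucleophilic oxidant that spares the dithiane, converts C–B into C–OH without creating a stereocentre.

Step 4
Reactants: 10 primary alcohol
Product: 11 (5R)-5-[(tert-butyldimethylsilyl)oxy]-3,3-dimethyl-6-(2-methyl-1,3-dithian-2-yl)hexanal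
Conditions: (COCl)2, DMSO, CH2Cl2, −78 °C; Et3N, −78 → 0 °C
Reagents that add atoms: none
Why: Swern oxidation stops cleanly at the aldehyde and tolerates the dithiane and the silyl ether.

Step 5
Reactants: 11 aldehyde; 12 isopropenylmagnesium bromide
Product: 13 (7R)-7-[(tert-butyldimethylsilyl)oxy]-2,5,5-trimethyl-8-(2-methyl-1,3-dithian-2-yl)oct-1-en-3-ol (both C3 epimers)
Conditions: CH2=C(Me)MgBr, THF, −78 → 0 °C; aq. NH4Cl
Reagents that add atoms: none
Why: Grignard 1,2-addition gives the 2-methylallylic alcohol as an epimer mixture at the new carbinol, which does not matter because that carbon becomes sp2 in the next step.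

Step 6
Reactants: 13 allylic alcohol; 14 triethyl orthoacetate
Product: 16 ethyl (4E,9R)-9-[(tert-butyldimethylsilyl)oxy]-4,7,7-trimethyl-10-(2-methyl-1,3-dithian-2-yl)dec-4-enoate, via ketene acetal 15 (not isolated)
Conditions: MeC(OEt)3 (excess), EtCO2H (0.1 equiv), 140 °C, EtOH distilled off
Reagents that add atoms: none
Why: Johnson–Claisen [3,3]-sigmatropic rearrangement through a chair transition state with the carbinol side chain equatorial forms the ring bond C5–C6 and the (E)-trisubstituted C7=C8 alkene (typically above 95:5) while erasing the epimeric carbinol centre, with C1 remote and untouched.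

Step 7
Reactants: 16 ester
Product: 17 (4E,9R)-9-[(tert-butyldimethylsilyl)oxy]-4,7,7-trimethyl-10-(2-methyl-1,3-dithian-2-yl)dec-4-enal
Conditions: i-Bu2AlH (1.1 equiv), CH2Cl2, −78 °C; aq. potassium sodium tartrate (KNaC4H4O6)
Reagents that add atoms: none
Why: DIBAL-H half-reduction, in which the tetrahedral aluminium hemiacetal is stable at −78 °C and releases the aldehyde only on work-up.

Step 8
Reactants: 17 dithiane aldehyde
Product: 18 (4E,9R)-9-[(tert-butyldimethylsilyl)oxy]-4,7,7-trimethyl-11-oxododec-4-enal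
Conditions: MeI (excess), CaCO3, MeCN–H2O 9:1, 45 °C
Reagents that add atoms: water (O)
Why: Alkylative dithiane hydrolysis (S-methylation, then hydrolysis buffered by CaCO3) unmasks the methyl ketone without affecting the aldehyde, the alkene or the silyl ether.

Step 9
Reactants: 18 keto-aldehyde
Product: 19 tert-butyldimethyl{[(1R,3E,7E)-3,7,10,10-tetramethylcycloundeca-3,7-dien-1-yl]oxy}silane
Conditions: TiCl3(DME)1.5, Zn–Cu couple, DME, reflux; 18 added by syringe pump over 30 h (final ca. 2 mM)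
Reagents that add atoms: none
Why: Intramolecular McMurry coupling on low-valent titanium under high dilution closes the ring at C3=C4, and the (E)-alkene is expected as the less strained geometry of the 1,5-diene in this 11-membered ring, by analogy with titanium-induced keto-aldehyde closures of humulene-type rings; no stereocentre is touched.

Step 10
Reactants: 19 macrocyclic silyl ether
Product: 20 (1R,3E,7E)-3,7,10,10-tetramethylcycloundeca-3,7-dien-1-ol
Conditions: Bu4NF, THF, rt
Reagents that add atoms: none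
Why: Fluoride-driven desilylation (strong Si–F bond) frees the secondary alcohol with its configuration unchanged.

Step 11
Reactants: 21 4-[(tert-butyldimethylsilyl)oxy]benzaldehyde; 22 methyl 2-[bis(2,2,2-trifluoroethoxy)phosphoryl]acetate
Product: 25 (2Z)-3-(4-hydroxyphenyl)prop-2-enoic acid, via potassium phosphonate carbanion 23 (not isolated), via methyl (Z)-cinnamate silyl ether 24 (not isolated)
Conditions: 22, KN(SiMe3)2, 18-crown-6, THF, −78 °C; add 21; then LiOH, MeOH–H2O, rt, dark; 1 M HCl to pH 3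
Reagents that add atoms: lithium hydroxide ([Li+].[OH-])
Why: Still–Gennari modification of the Horner–Wadsworth–Emmons reaction gives the (Z)-enoate under kinetic control because the electron-poor phosphonate eliminates fast, and LiOH then saponifies the methyl ester and cleaves the aryl silyl ether without touching the alkene geometry.

Step 12
Reactants: 20 (1R)-alcohol; 25 (Z)-4-hydroxycinnamic acid
Product: 26 (1S,3E,7E)-3,7,10,10-tetramethylcycloundeca-3,7-dien-1-yl (2Z)-3-(4-hydroxyphenyl)prop-2-enoate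
Conditions: PPh3, DIAD, THF, 0 °C → rt, dark
Reagents that add atoms: none
Why: Mitsunobu esterification displaces the activated C1 oxygen by the carboxylate with clean SN2 inversion (1R → 1S), the carboxylic acid (pKa about 4.5) reacts in preference to the phenol, and the near-neutral conditions keep the (Z)-alkene.

## Compound list

1 | (R)-epichlorohydrin, (2R)-2-(chloromethyl)oxirane | ClC[C@H]1CO1 | starting material
2 | prenylmagnesium chloride, (3-methylbut-2-en-1-yl)magnesium chloride | CC(C)=CC[Mg]Cl | starting material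
3 | chloromagnesium (2R)-1-chloro-4,4-dimethylhex-5-en-2-olate | ClC[C@H](O[Mg]Cl)CC(C)(C)C=C | intermediate
4 | (2R)-2-(2,2-dimethylbut-3-en-1-yl)oxirane | C=CC(C)(C)C[C@@H]1CO1 | intermediate
5 | 2-methyl-1,3-dithiane | CC1SCCCS1 | starting material
6 | 2-lithio-2-methyl-1,3-dithiane | [Li]C1(C)SCCCS1 | intermediate
7 | lithium (2R)-4,4-dimethyl-1-(2-methyl-1,3-dithian-2-yl)hex-5-en-2-olate | C=CC(C)(C)C[C@@H](O[Li])CC1(C)SCCCS1 | intermediate
8 | tert-butyl{[(2R)-4,4-dimethyl-1-(2-methyl-1,3-dithian-2-yl)hex-5-en-2-yl]oxy}dimethylsilane | C=CC(C)(C)C[C@@H](O[Si](C)(C)C(C)(C)C)CC1(C)SCCCS1 | intermediate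
9 | 9-{(5R)-5-[(tert-butyldimethylsilyl)oxy]-3,3-dimethyl-6-(2-methyl-1,3-dithian-2-yl)hexyl}-9-borabicyclo[3.3.1]nonane | C(CC(C)(C)C[C@@H](O[Si](C)(C)C(C)(C)C)CC1(C)SCCCS1)B2C3CCCC2CCC3 | intermediate
10 | (5R)-5-[(tert-butyldimethylsilyl)oxy]-3,3-dimethyl-6-(2-methyl-1,3-dithian-2-yl)hexan-1-ol | OCCC(C)(C)C[C@@H](O[Si](C)(C)C(C)(C)C)CC1(C)SCCCS1 | intermediate
11 | (5R)-5-[(tert-butyldimethylsilyl)oxy]-3,3-dimethyl-6-(2-methyl-1,3-dithian-2-yl)hexanal | O=CCC(C)(C)C[C@@H](O[Si](C)(C)C(C)(C)C)CC1(C)SCCCS1 | intermediate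
12 | isopropenylmagnesium bromide, prop-1-en-2-ylmagnesium bromide | CC(=C)[Mg]Br | starting material
13 | (7R)-7-[(tert-butyldimethylsilyl)oxy]-2,5,5-trimethyl-8-(2-methyl-1,3-dithian-2-yl)oct-1-en-3-ol, both C3 epimers | C=C(C)C(O)CC(C)(C)C[C@@H](O[Si](C)(C)C(C)(C)C)CC1(C)SCCCS1 | intermediate
14 | triethyl orthoacetate, 1,1,1-triethoxyethane | CC(OCC)(OCC)OCC | starting material
15 | tert-butyl{[(2R)-6-[(1-ethoxyethenyl)oxy]-4,4,7-trimethyl-1-(2-methyl-1,3-dithian-2-yl)oct-7-en-2-yl]oxy}dimethylsilane (ketene acetal, both C6 epimers) | C=C(OCC)OC(CC(C)(C)C[C@@H](O[Si](C)(C)C(C)(C)C)CC1(C)SCCCS1)C(C)=C | intermediate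
16 | ethyl (4E,9R)-9-[(tert-butyldimethylsilyl)oxy]-4,7,7-trimethyl-10-(2-methyl-1,3-dithian-2-yl)dec-4-enoate | CCOC(=O)CC/C(C)=C/CC(C)(C)C[C@@H](O[Si](C)(C)C(C)(C)C)CC1(C)SCCCS1 | intermediate
17 | (4E,9R)-9-[(tert-butyldimethylsilyl)oxy]-4,7,7-trimethyl-10-(2-methyl-1,3-dithian-2-yl)dec-4-enal | O=CCC/C(C)=C/CC(C)(C)C[C@@H](O[Si](C)(C)C(C)(C)C)CC1(C)SCCCS1 | intermediate
18 | (4E,9R)-9-[(tert-butyldimethylsilyl)oxy]-4,7,7-trimethyl-11-oxododec-4-enal | O=CCC/C(C)=C/CC(C)(C)C[C@@H](O[Si](C)(C)C(C)(C)C)CC(C)=O | intermediate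
19 | tert-butyldimethyl{[(1R,3E,7E)-3,7,10,10-tetramethylcycloundeca-3,7-dien-1-yl]oxy}silane | C/C1=C\CC(C)(C)C[C@@H](O[Si](C)(C)C(C)(C)C)C/C(C)=C/CC1 | intermediate
20 | (1R,3E,7E)-3,7,10,10-tetramethylcycloundeca-3,7-dien-1-ol | C/C1=C\CC(C)(C)C[C@@H](O)C/C(C)=C/CC1 | intermediate
21 | 4-[(tert-butyldimethylsilyl)oxy]benzaldehyde | O=Cc1ccc(O[Si](C)(C)C(C)(C)C)cc1 | starting material
22 | methyl 2-[bis(2,2,2-trifluoroethoxy)phosphoryl]acetate | COC(=O)CP(=O)(OCC(F)(F)F)OCC(F)(F)F | starting material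
23 | potassium salt of the α-carbanion of 22 | [K+].COC(=O)[CH-]P(=O)(OCC(F)(F)F)OCC(F)(F)F | intermediate
24 | methyl (2Z)-3-{4-[(tert-butyldimethylsilyl)oxy]phenyl}prop-2-enoate | COC(=O)/C=C\c1ccc(O[Si](C)(C)C(C)(C)C)cc1 | intermediate
25 | (2Z)-3-(4-hydroxyphenyl)prop-2-enoic acid | OC(=O)/C=C\c1ccc(O)cc1 | intermediate
26 | (1S,3E,7E)-3,7,10,10-tetramethylcycloundeca-3,7-dien-1-yl (2Z)-3-(4-hydroxyphenyl)prop-2-enoate | C/C1=C\CC(C)(C)C[C@H](OC(=O)/C=C\c2ccc(O)cc2)C/C(C)=C/CC1 | target

## Step count and risks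

Total steps: 12. Longest linear sequence: 11 (steps 1–10 and 12; step 11 is a one-step side branch).

Most likely to fail:

**Step 9 (titanium-induced ring closure).** Oligomerisation or an E/Z mixture at the new C3=C4 alkene is possible, and the β-silyloxy ketone is an untested partner. The fallback sets out from 18 and comes back at 19. Both carbonyls of 18 are methylenated with Ph3P=CH2 (Ph3PCH3Br, KN(SiMe3)2, THF, 0 °C) to give tert-butyl{[(4S,8E)-2,6,6,9-tetramethyltrideca-1,8,12-trien-4-yl]oxy}dimethylsilane F1. The descriptor reads S here only because the CIP ranking of the two CH2 arms changes; the centre is not touched. Ring-closing metathesis of F1 with second-generation Hoveyda–Grubbs catalyst, RuCl2(H2IMes)(=CH–C6H4-2-O-i-Pr), in toluene at 80 °C and 1 mM with ethene purged, closes the same C3=C4 bond under reversible conditions and gives 19.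

**Step 12 (Mitsunobu with a phenolic (Z)-cinnamic acid on a macrocyclic secondary alcohol).** Elimination, aryl ether formation or Z → E leakage are the concerns. The fallback sets out from 20 and comes back at 26. MsCl and Et3N in CH2Cl2 at 0 °C give (1R,3E,7E)-3,7,10,10-tetramethylcycloundeca-3,7-dien-1-yl methanesulfonate F2. Acid 25 with Cs2CO3 (0.5 equiv) in DMF gives caesium (2Z)-3-(4-hydroxyphenyl)prop-2-enoate F3, which displaces the sulfonate of F2 at 50 °C in the dark by SN2 with inversion to give 26.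

**Step 1 (γ- versus α-attack of the prenyl Grignard reagent on the epoxide).** The linear prenyl isomer may form in significant amounts. The fallback sets out from 1 and comes back at 8.
- Isobutyronitrile deprotonated with LiN(i-Pr)2 (THF, −78 °C) attacks the epoxide CH2 of 1 to give lithium (2R)-1-chloro-4-cyano-4-methylpentan-2-olate F4, which aqueous NaOH closes to 2,2-dimethyl-3-[(2R)-oxiran-2-yl]propanenitrile F5.
- F5 is opened by 6 to lithium (2R)-4-cyano-4-methyl-1-(2-methyl-1,3-dithian-2-yl)pentan-2-olate F6, which is silylated in the flask (TBSCl, DMPU) to (4R)-4-[(tert-butyldimethylsilyl)oxy]-2,2-dimethyl-5-(2-methyl-1,3-dithian-2-yl)pentanenitrile F7.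
- i-Bu2AlH (toluene, −78 °C, then dilute HCl) reduces the nitrile to (4R)-4-[(tert-butyldimethylsilyl)oxy]-2,2-dimethyl-5-(2-methyl-1,3-dithian-2-yl)pentanal F8, and Wittig methylenation with Ph3P=CH2 converts F8 into 8.

## Further compounds

F1 | step 9 | tert-butyl{[(4S,8E)-2,6,6,9-tetramethyltrideca-1,8,12-trien-4-yl]oxy}dimethylsilane | C=CCC/C(C)=C/CC(C)(C)C[C@@H](O[Si](C)(C)C(C)(C)C)CC(C)=C
F2 | step 12 | (1R,3E,7E)-3,7,10,10-tetramethylcycloundeca-3,7-dien-1-yl methanesulfonate | C/C1=C\CC(C)(C)C[C@@H](OS(C)(=O)=O)C/C(C)=C/CC1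
F3 | step 12 | caesium (2Z)-3-(4-hydroxyphenyl)prop-2-enoate | [Cs+].[O-]C(=O)/C=C\c1ccc(O)cc1
F4 | step 1 | lithium (2R)-1-chloro-4-cyano-4-methylpentan-2-olate | ClC[C@H](O[Li])CC(C)(C)C#N
F5 | step 1 | 2,2-dimethyl-3-[(2R)-oxiran-2-yl]propanenitrile | N#CC(C)(C)C[C@@H]1CO1
F6 | step 1 | lithium (2R)-4-cyano-4-methyl-1-(2-methyl-1,3-dithian-2-yl)pentan-2-olate | N#CC(C)(C)C[C@@H](O[Li])CC1(C)SCCCS1
F7 | step 1 | (4R)-4-[(tert-butyldimethylsilyl)oxy]-2,2-dimethyl-5-(2-methyl-1,3-dithian-2-yl)pentanenitrile | N#CC(C)(C)C[C@@H](O[Si](C)(C)C(C)(C)C)CC1(C)SCCCS1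
F8 | step 1 | (4R)-4-[(tert-butyldimethylsilyl)oxy]-2,2-dimethyl-5-(2-methyl-1,3-dithian-2-yl)pentanal | O=CC(C)(C)C[C@@H](O[Si](C)(C)C(C)(C)C)CC1(C)SCCCS1
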